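**Plan**
- Retrosynthetic cuts, in order: phenol O–H (TIPS ether) and the C1 oxidation level (acid from aldehyde); the C1–C2 bond (hydroformylation); the C13–C14 bond (sp3–sp3 coupling); then C3–C2 and C4–CH3 on one half (vinylation and methylalumination of a terminal alkyne) and the C22–aryl bond on the other.
- Enabling feature: the C1 carboxyl, the methyl-bearing stereocentre C2 and the C3=C4 alkene are exactly what branched 1,2-hydroformylation of the vinyl group of a 4,4-disubstituted 1,3-diene leaves behind. The only ring, the benzene ring, lies 18 methylenes away and is bought in.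
- Forward: aryl–C22 bond (aryl Grignard plus 1,9-dibromononane). In parallel, undec-10-yn-1-ol is turned into the (E)-dienol (C4–CH3, then C3–C2; vinyl bromide supplies C2 and the C2 methyl carbon). The halves are joined at C13–C14, then C1–C2 is made, the aldehyde oxidised and the silyl ether removed. No ring is formed.
- Stereochemistry: the E C3=C4 alkene comes from syn-carboalumination and stereoretentive cross-coupling; C2 (R) comes from the chiral rhodium catalyst in the hydroformylation.

Key step: step 6

Assumption: the sense of induction of the bis(diazaphospholane) ligand on this diene cannot be assigned with certainty in advance; the (S,S,S)-ligand is written as the one taken to give 2R, and its antipode would be used if a model run shows the opposite sense.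

**Step 1**
Reactants: 1 4-bromophenol
Product: 2 (4-bromophenoxy)triisopropylsilane
Conditions: TIPSCl, imidazole, DMF, rt
Reagents that add atoms: triisopropylsilyl chloride, CC(C)[Si](Cl)(C(C)C)C(C)C
Why: Silylation of a phenol with a silyl chloride and imidazole is routine, and the bulky aryl TIPS ether should withstand Grignard reagents, syngas and buffered chlorite yet leave with fluoride at the end.

**Step 2**
Reactants: 2 (4-bromophenoxy)triisopropylsilane; 3 1,9-dibromononane
Product: 5 [4-(9-bromononyl)phenoxy]triisopropylsilane, via arylmagnesium bromide 4 (not isolated)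
Conditions: Mg, THF, reflux; then added to 3 (3 equiv), Li2CuCl4 (3 mol%), THF, 0 °C to rt
Reagents that add atoms: magnesium, [Mg] (kept only in intermediate 4)
Why: Copper-catalysed (Kochi-type) cross-coupling of an aryl Grignard reagent with a primary alkyl bromide is established for α,ω-dibromoalkanes, and inverse addition to a threefold excess of the dibromide (surplus recovered by distillation) should keep double arylation low.

**Step 3**
Reactants: 6 undec-10-yn-1-ol; 7 trimethylaluminium; 8 vinyl bromide
Product: 10 (E)-10-methyltrideca-10,12-dien-1-ol, via alkenylalane 9 (not isolated)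
Conditions: 7 (3 equiv), Cp2ZrCl2 (25 mol%), CH2Cl2, 0 °C to rt; volatiles removed; then 8 (2 equiv), Pd(PPh3)4 (3 mol%), ZnCl2 (30 mol%), THF, rt; aq. Rochelle salt
Reagents that add atoms: none
Why: Zirconium-catalysed methylalumination (Negishi carboalumination) adds Me–Al syn across the terminal alkyne with methyl at the internal carbon, the hydroxyl being capped in situ as an inert aluminium alkoxide, and the Pd/Zn-catalysed Negishi cross-coupling with vinyl bromide proceeds with retention, so the E trisubstituted alkene is fixed here.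

**Step 4**
Reactants: 10 (E)-10-methyltrideca-10,12-dien-1-ol
Product: 11 (E)-10-methyltrideca-10,12-dien-1-yl 4-methylbenzenesulfonate
Conditions: TsCl, Et3N, DMAP (cat.), CH2Cl2, 0 °C to rt
Reagents that add atoms: 4-toluenesulfonyl chloride, Cc1ccc(cc1)S(=O)(=O)Cl
Why: Sulfonylation of a primary alcohol under amine base is standard and does not touch the neutral conjugated diene.

**Step 5**
Reactants: 5 [4-(9-bromononyl)phenoxy]triisopropylsilane; 11 (E)-10-methyltrideca-10,12-dien-1-yl 4-methylbenzenesulfonate
Product: 13 (E)-triisopropyl[4-(19-methyldocosa-19,21-dienyl)phenoxy]silane, via alkylmagnesium bromide 12 (not isolated)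
Conditions: 5 (1.3 equiv), Mg, THF, 40 °C; then 11, Li2CuCl4 (5 mol%), THF, −78 °C to rt
Reagents that add atoms: magnesium, [Mg] (kept only in intermediate 12)
Why: Copper-catalysed sp3–sp3 coupling of a primary alkyl Grignard reagent with a primary tosylate (Fouquet–Schlosser conditions) is reliable for long chains, conjugated dienes are inert to catalytic organocopper species, and the aryl silyl ether tolerates the Grignard reagent.

**Step 6**
Reactants: 13 (E)-triisopropyl[4-(19-methyldocosa-19,21-dienyl)phenoxy]silane
Product: 14 (2R,3E)-2,4-dimethyl-22-[4-(triisopropylsilyloxy)phenyl]docos-3-enal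
Conditions: Rh(acac)(CO)2 (1 mol%), (S,S,S)-BisDiazaphos (bis-3,4-diazaphospholane ligand, 1.2 mol%), CO/H2 (1:1, 10 bar), THF, 40 °C; crude product taken directly into step 7
Reagents that add atoms: carbon monoxide, [C-]#[O+]
Why: The Rh–H species carrying the chiral bis(diazaphospholane) inserts the terminal vinyl group of 13 with hydride going to the CH2 terminus (the future C2 methyl), giving an η3-allyl rhodium spanning C2–C4; CO migratory insertion at the secondary terminus C2 and hydrogenolysis of the acyl release 14 and return Rh–H. The closest known reaction type is the rhodium/bis(diazaphospholane)-catalysed asymmetric hydroformylation of terminal 1,3-dienes to α-methyl-β,γ-unsaturated aldehydes. No ring is closed; one C–C bond (C1–C2) is made. The single new stereocentre C2 is under catalyst control: the chiral diazaphospholane pocket decides which face of the vinyl group receives hydride and then the acyl carbon, and the ligand antipode is chosen to give 2R. The step needs branched 1,2-regioselectivity, retention of the E C3=C4 alkene and no migration of that alkene into conjugation; the fully substituted C4 terminus disfavours both acylation there (a quaternary aldehyde) and an η1-allyl at C4 (the only pathway that could scramble the alkene geometry), and the neutral medium at 40 °C should leave the α-proton untouched. The aryl silyl ether and the trisubstituted alkene of the product are inert to the catalyst, so a second hydroformylation is not expected.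

**Step 7**
Reactants: 14 (2R,3E)-2,4-dimethyl-22-[4-(triisopropylsilyloxy)phenyl]docos-3-enal
Product: 15 (2R,3E)-2,4-dimethyl-22-[4-(triisopropylsilyloxy)phenyl]docos-3-enoic acid
Conditions: NaClO2, NaH2PO4, 2-methyl-2-butene (excess), t-BuOH/THF/H2O, 0 °C
Reagents that add atoms: sodium chlorite, [Na+].[O-]Cl=O
Why: Pinnick oxidation at about pH 4 converts aldehydes to acids without enolisation, so C2 and the β,γ-position of the alkene should be preserved, while 2-methyl-2-butene traps hypochlorous acid before it reaches the trisubstituted alkene or the arene.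

**Step 8**
Reactants: 15 (2R,3E)-2,4-dimethyl-22-[4-(triisopropylsilyloxy)phenyl]docos-3-enoic acid
Product: 16 elenic acid, (2R,3E)-22-(4-hydroxyphenyl)-2,4-dimethyldocos-3-enoic acid
Conditions: TBAF (3 equiv), AcOH (1.5 equiv), THF, 0 °C to rt; dilute acid work-up
Reagents that add atoms: none
Why: Fluoride-mediated cleavage of an aryl silyl ether is fast, and with the acid present as its carboxylate and acetic acid buffering the phenoxide, α-deprotonation (epimerisation or conjugation) is not expected.

**Compound list**
1 | 4-bromophenol | Oc1ccc(Br)cc1 | starting material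
2 | (4-bromophenoxy)triisopropylsilane | CC(C)[Si](Oc1ccc(Br)cc1)(C(C)C)C(C)C | intermediate
3 | 1,9-dibromononane | BrCCCCCCCCCBr | starting material
4 | [4-(triisopropylsilyloxy)phenyl]magnesium bromide | CC(C)[Si](Oc1ccc([Mg]Br)cc1)(C(C)C)C(C)C | intermediate
5 | [4-(9-bromononyl)phenoxy]triisopropylsilane | CC(C)[Si](Oc1ccc(CCCCCCCCCBr)cc1)(C(C)C)C(C)C | intermediate
6 | undec-10-yn-1-ol | C#CCCCCCCCCCO | starting material
7 | trimethylaluminium | C[Al](C)C | starting material
8 | vinyl bromide | C=CBr | starting material
9 | dimethyl[(1E)-11-(dimethylalumanyloxy)-2-methylundec-1-en-1-yl]alumane (Al and the C2 methyl cis) | C[Al](C)/C=C(\C)CCCCCCCCCO[Al](C)C | intermediate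
10 | (E)-10-methyltrideca-10,12-dien-1-ol | C=C/C=C(\C)CCCCCCCCCO | intermediate
11 | (E)-10-methyltrideca-10,12-dien-1-yl 4-methylbenzenesulfonate | C=C/C=C(\C)CCCCCCCCCOS(=O)(=O)c1ccc(C)cc1 | intermediate
12 | {9-[4-(triisopropylsilyloxy)phenyl]nonyl}magnesium bromide | CC(C)[Si](Oc1ccc(CCCCCCCCC[Mg]Br)cc1)(C(C)C)C(C)C | intermediate
13 | (E)-triisopropyl[4-(19-methyldocosa-19,21-dienyl)phenoxy]silane | C=C/C=C(\C)CCCCCCCCCCCCCCCCCCc1ccc(O[Si](C(C)C)(C(C)C)C(C)C)cc1 | intermediate
14 | (2R,3E)-2,4-dimethyl-22-[4-(triisopropylsilyloxy)phenyl]docos-3-enal | C/C(=C\[C@@H](C)C=O)CCCCCCCCCCCCCCCCCCc1ccc(O[Si](C(C)C)(C(C)C)C(C)C)cc1 | intermediate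
15 | (2R,3E)-2,4-dimethyl-22-[4-(triisopropylsilyloxy)phenyl]docos-3-enoic acid | C/C(=C\[C@@H](C)C(=O)O)CCCCCCCCCCCCCCCCCCc1ccc(O[Si](C(C)C)(C(C)C)C(C)C)cc1 | intermediate
16 | elenic acid, (2R,3E)-22-(4-hydroxyphenyl)-2,4-dimethyldocos-3-enoic acid | C/C(=C\[C@@H](C)C(=O)O)CCCCCCCCCCCCCCCCCCc1ccc(O)cc1 | target

**Count**
Total steps: 8. Longest linear sequence: 6 steps (1, 2, 5, 6, 7, 8 from 4-bromophenol; equally 3, 4, 5, 6, 7, 8 from undec-10-yn-1-ol).

**Steps most likely to fail**

1. Step 6. Face selection at C2 may be insufficient on this 4,4-disubstituted diene, linear or 1,4-hydroformylation may compete, or the β,γ-unsaturated aldehyde may drift into conjugation or epimerise before oxidation. The fallback sets out from diene 13 and rejoins at acid 15, placing the C2 methyl by auxiliary control instead.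
   - 9-BBN (THF, 0 °C to rt; NaBO3·4H2O) hydroborates only the terminal vinyl group to give (E)-4-methyl-22-[4-(triisopropylsilyloxy)phenyl]docos-3-en-1-ol F1.
   - TEMPO/PhI(OAc)2 in aqueous MeCN oxidises it to (E)-4-methyl-22-[4-(triisopropylsilyloxy)phenyl]docos-3-enoic acid F2.
   - Pivaloyl chloride/Et3N followed by lithiated (R)-4-benzyloxazolidin-2-one gives (R)-4-benzyl-3-[(E)-4-methyl-22-[4-(triisopropylsilyloxy)phenyl]docos-3-enoyl]oxazolidin-2-one F3.
   - Evans alkylation (NaHMDS, MeI, THF, −78 °C) delivers methyl to the Z-enolate face away from the benzyl group and gives (R)-4-benzyl-3-[(2R,3E)-2,4-dimethyl-22-[4-(triisopropylsilyloxy)phenyl]docos-3-enoyl]oxazolidin-2-one F4.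
   - LiOH/H2O2 (THF/H2O, 0 °C) then releases 15.

2. Step 3. The one-pot cross-coupling of an alkenylalane that also carries an aluminium alkoxide may stall, or methyl transfer from residual methylaluminium species may consume the vinyl bromide. The fallback sets out from alkyne 6 and returns at dienol 10. The same methylalumination is quenched with iodine (THF, −30 °C) to give (E)-11-iodo-10-methylundec-10-en-1-ol F5, which is isolated and purified. A separate Suzuki–Miyaura coupling with vinylboronic acid pinacol ester (PdCl2(dppf), K2CO3, THF/H2O, 60 °C) then gives 10.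

3. Step 2. The copper-catalysed aryl–alkyl coupling may be sluggish, and arylation at both ends of the dibromide may erode the mono-coupled product. The fallback sets out from aryl bromide 2 and returns at bromide 5. Sonogashira coupling with non-8-yn-1-ol (PdCl2(PhCN)2, P(t-Bu)3, CuI, i-Pr2NH, dioxane, rt) gives 9-[4-(triisopropylsilyloxy)phenyl]non-8-yn-1-ol F6. Hydrogenation (H2, Pd/C, EtOAc) gives 9-[4-(triisopropylsilyloxy)phenyl]nonan-1-ol F7. Appel bromination (CBr4, PPh3, CH2Cl2, 0 °C) gives 5.

**Further compounds**
F1 | step 6 | (E)-4-methyl-22-[4-(triisopropylsilyloxy)phenyl]docos-3-en-1-ol | C/C(=C\CCO)CCCCCCCCCCCCCCCCCCc1ccc(O[Si](C(C)C)(C(C)C)C(C)C)cc1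
F2 | step 6 | (E)-4-methyl-22-[4-(triisopropylsilyloxy)phenyl]docos-3-enoic acid | C/C(=C\CC(=O)O)CCCCCCCCCCCCCCCCCCc1ccc(O[Si](C(C)C)(C(C)C)C(C)C)cc1
F3 | step 6 | (R)-4-benzyl-3-[(E)-4-methyl-22-[4-(triisopropylsilyloxy)phenyl]docos-3-enoyl]oxazolidin-2-one | C/C(=C\CC(=O)N1[C@H](Cc2ccccc2)COC1=O)CCCCCCCCCCCCCCCCCCc1ccc(O[Si](C(C)C)(C(C)C)C(C)C)cc1
F4 | step 6 | (R)-4-benzyl-3-[(2R,3E)-2,4-dimethyl-22-[4-(triisopropylsilyloxy)phenyl]docos-3-enoyl]oxazolidin-2-one | C/C(=C\[C@@H](C)C(=O)N1[C@H](Cc2ccccc2)COC1=O)CCCCCCCCCCCCCCCCCCc1ccc(O[Si](C(C)C)(C(C)C)C(C)C)cc1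
F5 | step 3 | (E)-11-iodo-10-methylundec-10-en-1-ol | C/C(=C\I)CCCCCCCCCO
F6 | step 2 | 9-[4-(triisopropylsilyloxy)phenyl]non-8-yn-1-ol | OCCCCCCCC#Cc1ccc(O[Si](C(C)C)(C(C)C)C(C)C)cc1
F7 | step 2 | 9-[4-(triisopropylsilyloxy)phenyl]nonan-1-ol | OCCCCCCCCCc1ccc(O[Si](C(C)C)(C(C)C)C(C)C)cc1
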